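**Retrosynthetic overview**

1. The target is epicatechin 3-O-gallate-(4β→8)-epigallocatechin 3-O-gallate-(4β→8)-catechin 3-O-gallate; it comes from its 22-fold O-benzyl ether by one global hydrogenolysis.
2. Key disconnection: the three C3–O acyl (ester) bonds, closed together in one late threefold O-galloylation of the benzylated trimer triol, which consumes three molecules of tri-O-benzylgallic acid per molecule of triol (new fluoride-relay acyl fluoride/silyl ether method).
3. The trimer triol comes from two 4β→8 interflavan bonds, each made from a C4–O ether (oxidative C4–H etherification with DDQ) by Lewis-acid arylation: middle + bottom unit first, then top unit + dimer.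
4. The monomers are O-benzylated (−)-epicatechin, (−)-epigallocatechin and (+)-catechin. No ring is built: all rings and the six C2/C3 stereocentres are bought, and only the two C4 centres are made.

Assumption: "4β" means the 4-substituent trans to the 3-oxygen in the 2,3-cis units (as in the target SMILES), and (−)-epicatechin, (−)-epigallocatechin, (+)-catechin and 3,4,5-tris(benzyloxy)benzoic acid (tri-O-benzylgallic acid) are bought.

**Route**

Step 1
Reactants: 1 (−)-epicatechin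
Product: 2 5,7,3',4'-tetra-O-benzyl-(−)-epicatechin
Conditions: BnBr (4.4 equiv), K2CO3, DMF, 0 °C to rt, Ar
Reagents that add atoms: benzyl bromide, BrCc1ccccc1
Why: Williamson ether synthesis: carbonate deprotonates only the four phenols, which are O-benzylated by SN2, while the secondary 3-OH and the C2/C3 stereocentres are untouched.

Step 2
Reactants: 2 5,7,3',4'-tetra-O-benzyl-(−)-epicatechin
Product: 3 5,7,3',4'-tetra-O-benzyl-4β-(2-ethoxyethoxy)-(−)-epicatechin
Conditions: DDQ (2,3-dichloro-5,6-dicyano-1,4-benzoquinone, 2 equiv), EtOCH2CH2OH (6 equiv), CH2Cl2, rt; then 4-(dimethylamino)pyridine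
Reagents that add atoms: 2-ethoxyethanol, CCOCCO
Why: DDQ oxidative benzylic C–H etherification: hydride abstraction from C4 (activated by the 5,7-dibenzyloxy ring A) gives a quinone-methide-type cation that the alcohol captures anti to the 3-OH, giving the 4β C–O bond (3,4-trans).

Step 3
Reactants: 4 (−)-epigallocatechin
Product: 5 5,7,3',4',5'-penta-O-benzyl-(−)-epigallocatechin
Conditions: BnBr (5.5 equiv), K2CO3, DMF, −10 °C to rt, Ar (degassed)
Reagents that add atoms: benzyl bromide, BrCc1ccccc1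
Why: Williamson ether synthesis on the five phenols under strict exclusion of air (the pyrogallol ring B is oxidation-prone), with the 3-OH and both stereocentres unchanged.

Step 4
Reactants: 5 5,7,3',4',5'-penta-O-benzyl-(−)-epigallocatechin
Product: 6 5,7,3',4',5'-penta-O-benzyl-4β-(2-ethoxyethoxy)-(−)-epigallocatechin
Conditions: DDQ (2 equiv), EtOCH2CH2OH (6 equiv), CH2Cl2, rt; then 4-(dimethylamino)pyridine
Reagents that add atoms: 2-ethoxyethanol, CCOCCO
Why: The same DDQ oxidative benzylic C–H etherification at C4, with the alcohol adding trans to the 3-OH (4β).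

Step 5
Reactants: 7 (+)-catechin
Product: 8 5,7,3',4'-tetra-O-benzyl-(+)-catechin
Conditions: BnBr (4.4 equiv), K2CO3, DMF, 0 °C to rt, Ar
Reagents that add atoms: benzyl bromide, BrCc1ccccc1
Why: Williamson ether synthesis on the four phenols, leaving the 3-OH free and the (2R,3S) centres unchanged.

Step 6
Reactants: 6 5,7,3',4',5'-penta-O-benzyl-4β-(2-ethoxyethoxy)-(−)-epigallocatechin; 8 5,7,3',4'-tetra-O-benzyl-(+)-catechin
Product: 9 nona-O-benzyl epigallocatechin-(4β→8)-catechin (dimer diol)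
Conditions: 8 (3 equiv), Me3SiOTf (0.1 equiv), CH2Cl2, −78 °C, 10 min; Et3N
Reagents that add atoms: none
Why: Lewis-acid-promoted SN1 Friedel–Crafts arylation (interflavan condensation): Me3SiOTf ionises the C4–O ether of 6 and C8 of 8, the most nucleophilic ring A carbon, adds to the C4 cation anti to the 3-OH, so the new C4 centre is 4β (3,4-trans), while the excess of 8 suppresses self-condensation.

Step 7
Reactants: 3 5,7,3',4'-tetra-O-benzyl-4β-(2-ethoxyethoxy)-(−)-epicatechin; 9 nona-O-benzyl epigallocatechin-(4β→8)-catechin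
Product: 10 trideca-O-benzyl epicatechin-(4β→8)-epigallocatechin-(4β→8)-catechin (trimer triol)
Conditions: 9 (1.1 equiv), Yb(OTf)3 (1 equiv), CH2Cl2, rt
Reagents that add atoms: none
Why: The same Friedel–Crafts interflavan condensation at near 1:1 stoichiometry: the C4 cation from 3 is attacked by C8 of the epigallocatechin unit of 9 (flanked by only one benzyloxy group, whereas every free C6 lies between two) from the face anti to the 3-OH, setting the second 4β centre.

Step 8
Reactants: 10 trideca-O-benzyl trimer triol; 11 3,4,5-tris(benzyloxy)benzoic acid (three equivalents are built in)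
Product: 14 docosa-O-benzyl trimer tris(3-O-gallate), via tris(benzyloxy)benzoyl fluoride 12 (not isolated), via tris(trimethylsilyl) ether 13 (not isolated)
Conditions: (a) 11 (4.5 equiv), cyanuric fluoride (1.6 equiv), pyridine, CH2Cl2, −10 °C to rt, filter, ice-water wash, dry, solution used as such; (b) 10, (Me3Si)2NH, Me3SiOTf (1 mol %), CH2Cl2, rt, evaporate; (c) a + b, Bu4N[Ph3SiF2] (15 mol %), THF, rt to 40 °C
Reagents that add atoms: tri-O-benzylgallic acid, OC(=O)c1cc(OCc5ccccc5)c(OCc5ccccc5)c(OCc5ccccc5)c1 (this is 11 and its acyl group enters 14 three times); cyanuric fluoride, Fc1nc(F)nc(F)n1 (gives the fluorine of 12); hexamethyldisilazane, C[Si](C)(C)N[Si](C)(C)C (gives the Me3Si groups of 13)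
Why: Proposed new method: fluoride-relay threefold galloylation in which three molecules of 11, each turned into acyl fluoride 12, are consumed per molecule of 13 (overall 10 + 3 × 11 gives 14 and the elements of three molecules of water, which leave as cyanuric acid, NH3 and Me3SiF): fluoride from Bu4N[Ph3SiF2] removes Me3Si from each hindered 3-O-silyl ether of 13, the naked tetrabutylammonium alkoxide adds to the small, hard acyl fluoride 12 and the fluoride it expels carries the chain while Me3SiF escapes as a gas, so the three ester C–O bonds form without base or a bulky acylpyridinium even at the two carbinols flanked by 4-aryl groups and with retention at every C3 because only O–Si and O–acyl bonds change; the closest known reaction types are fluoride-catalysed acylation of simple silyl ethers by acyl fluorides and silyl-ether/fluoride exchange click chemistry, neither shown on a flavan-3-ol oligomer or for a threefold galloylation.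

Step 9
Reactants: 14 docosa-O-benzyl trimer tris(3-O-gallate)
Product: 15 epicatechin 3-O-gallate-(4β→8)-epigallocatechin 3-O-gallate-(4β→8)-catechin 3-O-gallate (target)
Conditions: H2 (1 atm), Pd(OH)2/C, THF/MeOH/H2O, rt; filter, lyophilise
Reagents that add atoms: none
Why: Heterogeneous catalytic hydrogenolysis cleaves all 22 benzyl–O bonds to toluene, while the three esters, the interflavan bonds and all eight stereocentres are inert to H2 over Pd(OH)2/C at room temperature.

**Compound list**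

1 | (−)-epicatechin, (2R,3R)-2-(3,4-dihydroxyphenyl)chromane-3,5,7-triol | O[C@@H]1Cc2c(O)cc(O)cc2O[C@@H]1c1ccc(O)c(O)c1 | starting material

2 | 5,7,3',4'-tetra-O-benzyl-(−)-epicatechin (2R,3R; free 3-OH) | O[C@@H]1Cc2c(OCc5ccccc5)cc(OCc5ccccc5)cc2O[C@@H]1c1ccc(OCc5ccccc5)c(OCc5ccccc5)c1 | intermediate

3 | 5,7,3',4'-tetra-O-benzyl-4β-(2-ethoxyethoxy)-(−)-epicatechin (2R; 2,3-cis; 3,4-trans; free 3-OH) | O[C@@H]1[C@@H](OCCOCC)c2c(OCc5ccccc5)cc(OCc5ccccc5)cc2O[C@@H]1c1ccc(OCc5ccccc5)c(OCc5ccccc5)c1 | intermediate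

4 | (−)-epigallocatechin, (2R,3R)-2-(3,4,5-trihydroxyphenyl)chromane-3,5,7-triol | O[C@@H]1Cc2c(O)cc(O)cc2O[C@@H]1c1cc(O)c(O)c(O)c1 | starting material

5 | 5,7,3',4',5'-penta-O-benzyl-(−)-epigallocatechin (2R,3R; free 3-OH) | O[C@@H]1Cc2c(OCc5ccccc5)cc(OCc5ccccc5)cc2O[C@@H]1c1cc(OCc5ccccc5)c(OCc5ccccc5)c(OCc5ccccc5)c1 | intermediate

6 | 5,7,3',4',5'-penta-O-benzyl-4β-(2-ethoxyethoxy)-(−)-epigallocatechin (2R; 2,3-cis; 3,4-trans; free 3-OH) | O[C@@H]1[C@@H](OCCOCC)c2c(OCc5ccccc5)cc(OCc5ccccc5)cc2O[C@@H]1c1cc(OCc5ccccc5)c(OCc5ccccc5)c(OCc5ccccc5)c1 | intermediate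

7 | (+)-catechin, (2R,3S)-2-(3,4-dihydroxyphenyl)chromane-3,5,7-triol | O[C@H]1Cc2c(O)cc(O)cc2O[C@@H]1c1ccc(O)c(O)c1 | starting material

8 | 5,7,3',4'-tetra-O-benzyl-(+)-catechin (2R,3S; free 3-OH) | O[C@H]1Cc2c(OCc5ccccc5)cc(OCc5ccccc5)cc2O[C@@H]1c1ccc(OCc5ccccc5)c(OCc5ccccc5)c1 | intermediate

9 | nona-O-benzyl epigallocatechin-(4β→8)-catechin: C4 of the penta-O-benzylepigallocatechin unit (2,3-cis, 3,4-trans) bonded to C8 of tetra-O-benzylcatechin; both 3-OH free | O[C@@H]1[C@@H](c2c(OCc5ccccc5)cc(OCc5ccccc5)c3c2O[C@H](c2ccc(OCc5ccccc5)c(OCc5ccccc5)c2)[C@@H](O)C3)c2c(OCc5ccccc5)cc(OCc5ccccc5)cc2O[C@@H]1c1cc(OCc5ccccc5)c(OCc5ccccc5)c(OCc5ccccc5)c1 | intermediate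

10 | trideca-O-benzyl epicatechin-(4β→8)-epigallocatechin-(4β→8)-catechin; three 3-OH free | O[C@@H]1[C@@H](c2c(OCc5ccccc5)cc(OCc5ccccc5)c3c2O[C@H](c2ccc(OCc5ccccc5)c(OCc5ccccc5)c2)[C@@H](O)C3)c2c(OCc5ccccc5)cc(OCc5ccccc5)c([C@H]3c4c(OCc5ccccc5)cc(OCc5ccccc5)cc4O[C@H](c4ccc(OCc5ccccc5)c(OCc5ccccc5)c4)[C@@H]3O)c2O[C@@H]1c1cc(OCc5ccccc5)c(OCc5ccccc5)c(OCc5ccccc5)c1 | intermediate

11 | 3,4,5-tris(benzyloxy)benzoic acid (tri-O-benzylgallic acid) | OC(=O)c1cc(OCc5ccccc5)c(OCc5ccccc5)c(OCc5ccccc5)c1 | starting material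

12 | 3,4,5-tris(benzyloxy)benzoyl fluoride | FC(=O)c1cc(OCc5ccccc5)c(OCc5ccccc5)c(OCc5ccccc5)c1 | intermediate (not isolated)

13 | tris(3-O-trimethylsilyl) ether of 10 | C[Si](C)(C)O[C@@H]1[C@@H](c2c(OCc5ccccc5)cc(OCc5ccccc5)c3c2O[C@H](c2ccc(OCc5ccccc5)c(OCc5ccccc5)c2)[C@@H](O[Si](C)(C)C)C3)c2c(OCc5ccccc5)cc(OCc5ccccc5)c([C@H]3c4c(OCc5ccccc5)cc(OCc5ccccc5)cc4O[C@H](c4ccc(OCc5ccccc5)c(OCc5ccccc5)c4)[C@@H]3O[Si](C)(C)C)c2O[C@@H]1c1cc(OCc5ccccc5)c(OCc5ccccc5)c(OCc5ccccc5)c1 | intermediate (not isolated)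

14 | docosa-O-benzyl trimer tris(3-O-gallate): 10 with each 3-OH esterified by 3,4,5-tris(benzyloxy)benzoyl | O=C(O[C@@H]1[C@@H](c2c(OCc5ccccc5)cc(OCc5ccccc5)c3c2O[C@H](c2ccc(OCc5ccccc5)c(OCc5ccccc5)c2)[C@@H](OC(=O)c6cc(OCc5ccccc5)c(OCc5ccccc5)c(OCc5ccccc5)c6)C3)c2c(OCc5ccccc5)cc(OCc5ccccc5)c([C@H]3c4c(OCc5ccccc5)cc(OCc5ccccc5)cc4O[C@H](c4ccc(OCc5ccccc5)c(OCc5ccccc5)c4)[C@@H]3OC(=O)c6cc(OCc5ccccc5)c(OCc5ccccc5)c(OCc5ccccc5)c6)c2O[C@@H]1c1cc(OCc5ccccc5)c(OCc5ccccc5)c(OCc5ccccc5)c1)c6cc(OCc5ccccc5)c(OCc5ccccc5)c(OCc5ccccc5)c6 | intermediate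

15 | epicatechin 3-O-gallate-(4β→8)-epigallocatechin 3-O-gallate-(4β→8)-catechin 3-O-gallate (CNP0321910.1) | O=C(O[C@@H]1[C@@H](c2c(O)cc(O)c3c2O[C@H](c2ccc(O)c(O)c2)[C@@H](OC(=O)c2cc(O)c(O)c(O)c2)C3)c2c(O)cc(O)c([C@H]3c4c(O)cc(O)cc4O[C@H](c4ccc(O)c(O)c4)[C@@H]3OC(=O)c3cc(O)c(O)c(O)c3)c2O[C@@H]1c1cc(O)c(O)c(O)c1)c1cc(O)c(O)c(O)c1 | target

**Totals and risks**

Total step count: 9. Longest linear sequence: 6 (steps 3, 4, 6, 7, 8, 9, from 4).

The three steps most likely to fail:

Step 8 (the new threefold galloylation). The risk is incomplete acylation of the two carbinols next to the 4-aryl groups, or side reactions of the free alkoxides. The fallback gives up late-stage galloylation and acylates before the last coupling, by known chemistry. It sets out from 9, 3 and 11. Carbodiimide esterification of 9 with two equivalents of 11 (N,N'-dicyclohexylcarbodiimide, 4-(dimethylamino)pyridine, CH2Cl2, rt) gives the dimer bis(3-O-gallate) F1. The same esterification of 3 with one equivalent of 11 gives the 3-O-galloylated 4β-(2-ethoxyethoxy) electrophile F2. Me3SiOTf-catalysed condensation of F2 with F1 (CH2Cl2, −78 °C; the 3-acyloxy group covers the α face, so arylation is again 4β) then gives 14, where the route is rejoined before step 9.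

Step 7 (1:1 coupling of a monomer electrophile with a dimer nucleophile). The risk is self-condensation of 3 and attack at a C6 position. The fallback changes the leaving group and the activation mode. It sets out from 3: thiolysis with 2-mercaptobenzothiazole (BF3·OEt2, CH2Cl2, −40 °C) gives the 4β-(benzothiazol-2-ylthio) donor F3. This is coupled with 9 under thiophilic activation (AgBF4, THF, 0 °C), which ionises C4–S fast at low temperature. The product is 10, where the route is rejoined.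

Step 3 (direct penta-O-benzylation of the air-sensitive pyrogallol monomer). The risk is oxidation and C-benzylation. The fallback sets out from 4 and keeps free phenoxide concentration low. Peracetylation (Ac2O, pyridine, rt) gives hexa-O-acetyl-(−)-epigallocatechin F4. One-pot deacetylation/benzylation of the five aryl acetates (NaH, BnBr, H2O 5 equiv, DMF, 0 °C to rt) gives 3-O-acetyl-5,7,3',4',5'-penta-O-benzyl-(−)-epigallocatechin F5. Methanolysis (K2CO3, MeOH/THF, rt) gives 5, where the route is rejoined.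

**Further compounds**

F1 | step 8 | nona-O-benzyl epigallocatechin-(4β→8)-catechin bis[3-O-(3,4,5-tri-O-benzylgalloyl)] ester | O=C(O[C@@H]1[C@@H](c2c(OCc5ccccc5)cc(OCc5ccccc5)c3c2O[C@H](c2ccc(OCc5ccccc5)c(OCc5ccccc5)c2)[C@@H](OC(=O)c6cc(OCc5ccccc5)c(OCc5ccccc5)c(OCc5ccccc5)c6)C3)c2c(OCc5ccccc5)cc(OCc5ccccc5)cc2O[C@@H]1c1cc(OCc5ccccc5)c(OCc5ccccc5)c(OCc5ccccc5)c1)c6cc(OCc5ccccc5)c(OCc5ccccc5)c(OCc5ccccc5)c6
F2 | step 8 | 5,7,3',4'-tetra-O-benzyl-4β-(2-ethoxyethoxy)-(−)-epicatechin 3-O-(3,4,5-tri-O-benzylgallate) | O=C(O[C@@H]1[C@@H](OCCOCC)c2c(OCc5ccccc5)cc(OCc5ccccc5)cc2O[C@@H]1c1ccc(OCc5ccccc5)c(OCc5ccccc5)c1)c6cc(OCc5ccccc5)c(OCc5ccccc5)c(OCc5ccccc5)c6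
F3 | step 7 | 5,7,3',4'-tetra-O-benzyl-4β-(benzothiazol-2-ylthio)-(−)-epicatechin | O[C@@H]1[C@@H](Sc2nc3ccccc3s2)c2c(OCc5ccccc5)cc(OCc5ccccc5)cc2O[C@@H]1c1ccc(OCc5ccccc5)c(OCc5ccccc5)c1
F4 | step 3 | 3,5,7,3',4',5'-hexa-O-acetyl-(−)-epigallocatechin | CC(=O)O[C@@H]1Cc2c(OC(C)=O)cc(OC(C)=O)cc2O[C@@H]1c1cc(OC(C)=O)c(OC(C)=O)c(OC(C)=O)c1
F5 | step 3 | 3-O-acetyl-5,7,3',4',5'-penta-O-benzyl-(−)-epigallocatechin | CC(=O)O[C@@H]1Cc2c(OCc5ccccc5)cc(OCc5ccccc5)cc2O[C@@H]1c1cc(OCc5ccccc5)c(OCc5ccccc5)c(OCc5ccccc5)c1
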